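# Proposed synthesis of CNP0235031.1 (compound 30) by samarium ketyl–olefin closure of ring A

## Analysis of the target

The target 30 is a labdane diterpenoid of the ent series: a trans-fused decalin (ring A: C1–C5 and C10; ring B: C5–C10) with an exocyclic methylene on C8 (C17), an (E)-3-methylpenta-2,4-dienyl chain on C9 (C11–C16), the angular methyl C20 on C10, a methyl and a methyl ester (C19) on C4 and an acetoxy group on C1. This labdane numbering is used for every intermediate below. The five stereocentres C1 (S), C4 (R), C5 (S), C9 (R) and C10 (S) are contiguous: C20 is axial, the C19 ester is axial and cis to C20, H5 is trans to C20, the C1 acetoxy group is equatorial and cis to C20, and the C9 chain is equatorial and cis to C20. Equatorial O1 and equatorial C11 stand in a peri (syn-pentane) relation, so the C9 configuration of 30 cannot be relied on as the more stable one when C9 is enolisable next to a C8 carbonyl. C9 therefore has to be set kinetically and then kept away from base. The conjugated diene (acid, radicals, electrophiles), the exocyclic alkene (acid-induced migration) and the acetate (bases, nucleophiles) are the sensitive groups. The hindered axial C19 ester is robust, but it sits cis to the C6 arm and can act as an unwanted intramolecular acyl acceptor. The main difficulty is the congestion at C10, a quaternary carbon bonded to three further stereocentres (C1, C5, C9) and 1,3 to the quaternary C4. The strategy rests on the C1–C10 bond of ring A: C1 is a carbinol carbon and C10 a quaternary carbon, and in carbonyl form both are electrophilic (C1 as an aldehyde, C10 as the β-carbon of a C10=C9–C8 enoate). The bond thus joins two centres of like polarity and becomes accessible once the aldehyde carbon is turned into a nucleophilic ketyl; the closure also leaves C9 as an ester α-methylene and C8 as a carboxyl carbon, the handles needed for the side chain and for ring B.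

## Retrosynthetic reasoning

**30 ⇒ 29 (C8=C17).** The exocyclic methylene is removed first in the retrosynthesis because it is acid-labile and nothing later needs it. The forward step must methylenate the hindered ketone 29 without enolising it toward C9, so a non-basic gem-dimetallic methylene transfer is planned. The C1 acetate is already present in 29, so this step ends the synthesis with no protecting-group step after it.

**29 ⇒ 27, through the zinc reagent 28 (C7–C8).** Ring B is opened between the two arms that ring A carries on C5 and C10. C8 is the carboxyl carbon delivered by the enoate of the key step and C7 is the end of the C5 arm, so this is the only ring B bond that can be closed from atoms already in place. The forward reaction is an acyl substitution at C8 by a C7 carbon nucleophile. It must spare the C19 ester (which could close a five-membered ring with the C6 arm), the C1 acetate and the configuration at C9; a thioester paired with an alkylzinc under palladium catalysis meets all three demands.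

**27 ⇒ 26 ⇒ 25 (C7–I, C7–OH).** The iodide is traced back to the primary alcohol 26 and this to the silyl ether 25; these are functional-group changes under neutral conditions.

**25 ⇒ 23, through the aluminium alkoxide 24 (C8–S and O1–acetyl).** The thioester and the acetate are both derived from one lactone linkage C8(=O)–O1. Opening lactone 23 with a sulfur nucleophile and capturing the liberated O1 as its acetate supplies the acyl donor for ring B and the C1 acetoxy group of 30 in a single operation.

**23 ⇒ 18 + 21 (C9–C11).** The whole diene chain is attached as the five-carbon electrophile 21 to C9 of the lactone enolate 22. The cut is placed here, and in a lactone, because equilibration of C9 next to a C8 ketone is untrustworthy (equatorial C11 is syn-pentane to equatorial O1). In 18 the enolate lies in the mean plane of ring A and axial C20 on the neighbouring C10 blocks one face, so kinetic alkylation should give the configuration of 30. C9 is also the only enolisable carbon, since the C19 ester has no α-hydrogen.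

**18 ⇒ 17 (C8–O1).** The lactone is the cyclised form of the anti hydroxy ester 17; its formation needs only acid catalysis.

**17 ⇒ 16 (C1–C10, key disconnection).** Ring A is opened between the carbinol carbon and the quaternary carbon to give the acyclic aldehyde enoate 16. Both ends are electrophilic in 16, so the forward step needs one-electron reduction of the aldehyde to a ketyl, which then adds to the enoate β-carbon. The gain is large: ring A, the C1 alcohol and quaternary C10 are made in one step under the control of C4 and C5, the precursor has only two stereocentres, and the enoate brings C9 and C8.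

**16 ⇒ 15 ⇒ 13 + 14 (C10=C9).** The enoate is cut at its double bond to the C10 methyl ketone 13 and phosphonate 14. The C1 aldehyde must be carried as its acetal (15, 13) during the olefination because it would otherwise react first.

**13 ⇒ 12 ⇒ 11 (C1=C10 by ozonolysis).** The C10 ketone and the C1 aldehyde are the two halves of a C1=C10 double bond in cyclohexene 11. The six carbons of ring A are thus first assembled as a ring to fix C4 and C5, and the ring is then opened at the very bond that the key step re-forms with reversed polarity, after C9 and C8 have been inserted on C10.

**11 ⇒ 9, through enolate 10 (C4–CH3).** Quaternary C4 is made by C-methylation of the ester enolate, anti to the neighbouring C5 arm; this places the ester cis to that arm, as in 30.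

**9 ⇒ 8 ⇒ 3 + 7 (C4–C5 and C2–C3).** The cyclohexene is a Diels–Alder adduct of acrylimide 3 and diene 7. The auxiliary fixes the absolute configuration at C5, the only centre of the adduct that survives the methylation.

**7 ⇒ 6 ⇒ 4 + 5; 3 ⇒ 1 + 2; 21 ⇒ 20 ⇒ 19.** The diene comes from aldehyde 4 by two Wittig reactions, the first with ylide 5. The imide comes from auxiliary 1 and acid chloride 2. The side-chain bromide comes from enynol 19 by semihydrogenation to 20 and bromination.

## Alternatives that were turned down

**Alternative 1:** The angular methyl is disconnected (C10–C20) and delivered from O1 through a silicon tether. In the forward direction the (bromomethyl)dimethylsilyl ether A1 of a Δ5(10)-octalin-1-ol carrying the C4 ester and a C8 ketal would be treated under a stannane radical chain. The silylmethyl radical adds 5-exo to C10, the C5 radical is quenched by hydrogen from the face opposite the new bond, and the trans-fused oxasilolane A2 results; protodesilylation would later unveil C20 and free O1. In its favour, the cis relation of O1 and C20 is enforced by the tether. A 5-exo radical addition to a tetrasubstituted alkene is also a more dependable way to make a quaternary carbon than a 6-exo ketyl addition to a β,β-disubstituted enoate, so on this point the alternative is stronger. Against it, C5 is set by an intermolecular hydrogen-atom transfer to a tertiary radical next to quaternary C4, which the tether does not steer. A1 needs C1 and C4, 1,4-related across the ring, to be controlled independently on a preformed octalin. After A2 the side chain must be introduced at C9 of a C8 ketone, where enolisation toward C7 competes and the C9 configuration meets the peri problem. The chosen strategy offers in exchange a C9 that is the only enolisable position and is alkylated under the facial control of a lactone, and a C5 that is fixed before any ring is closed.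

**Alternative 2:** Ring B is disconnected at C9–C10 and C7–C8 as an intramolecular Diels–Alder reaction of an alkynoate tethered through O1. Thermolysis of ester A3 (the 4-silyloxybut-2-ynoate of a ring A dienol with the diene C10=C5–C6=C7) would give the tricyclic alkylidene lactone A4. In its favour, one reagent-free step forms two C–C bonds, ring B and quaternary C10, and C11 and C17 arrive with the dienophile; in bonds formed per step it is stronger than the chosen key step. Against it, the two-atom ester tether must adopt its disfavoured conformation to reach a diene terminus that is fully substituted, so forcing temperatures are expected. A4 also has the wrong oxidation pattern: C11 is a carboxyl carbon that must become a methylene, the C5=C6 and C8=C9 double bonds must be reduced or transposed with control of C5 and C9 (two stereocentres the key step does not set), and the C17 oxygen must be removed with allylic transposition. The chosen strategy instead brings C11 in as a methylene together with the complete diene chain in one alkylation and needs no redox corrections on ring B.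

**Alternative 3:** Both rings are disconnected at C3–C4 and C5–C10 as an intramolecular Diels–Alder reaction of the acyclic triene A5, a (Z)-2-silyloxy diene linked through C6–C9 to a (Z)-2-methyl enoate, giving the trans-octalin silyl enol ether A6. In its favour it is the most convergent plan: rings A and B and the centres C4, C5 and C10 come from one step, the C8 methylene and the C9 substituent are already in the tether, and few steps remain after the cycloaddition, so in step economy after the key step it is clearly stronger. Against it, the dienophile is a trisubstituted enoate and the diene terminus C10 bears two carbon substituents, one of which is forced to the inside of the s-cis diene. The cycloaddition would therefore be slow and would compete with a 1,5-hydrogen shift of the diene, and it would create two quaternary carbons in one transition state. Its stereochemical course (ring fusion, C4 against C5, C10 against C9) depends on a single allylic centre, and A5 with its two defined alkene geometries is itself a demanding target. The chosen strategy splits the same task into a Lewis-acid Diels–Alder reaction of an unhindered acrylimide and a ketyl addition to an activated alkene, so each quaternary carbon is made on its own, under a control element that can be named.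

Key step: step 11

## Remarks before the steps

- Aldehyde 4 and enynol 19 are treated as purchasable; 4 is otherwise available from propane-1,3-diol by monosilylation and oxidation.
- Ring carbons of all intermediates carry the labdane numbers of 30; where a name and a SMILES string differ, the SMILES string of the compound list is meant.

## Steps

Step 1
Reactants: 1 (S)-4-benzyloxazolidin-2-one; 2 acryloyl chloride
Product: 3 (S)-3-acryloyl-4-benzyloxazolidin-2-one
Conditions: LiCl, Et3N, THF, −20 °C → rt
Reagents that add atoms: none
Why: N-acylation of the oxazolidinone under mild lithium-assisted conditions, which avoids anionic polymerisation of the acrylate.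

Step 2
Reactants: 4 3-(tert-butyldimethylsilyloxy)propanal; 5 2-(triphenylphosphoranylidene)propanal
Product: 6 (E)-5-(tert-butyldimethylsilyloxy)-2-methylpent-2-enal
Conditions: toluene, 80 °C
Reagents that add atoms: none
Why: Wittig olefination with a stabilised ylide, which should give the (E)-2-methyl enal; the neutral ylide tolerates the β-silyloxy aldehyde.

Step 3
Reactants: 6 (E)-5-(tert-butyldimethylsilyloxy)-2-methylpent-2-enal
Product: 7 (E)-tert-butyldimethyl[(4-methylhexa-3,5-dien-1-yl)oxy]silane
Conditions: Ph3PCH3Br, KOtBu, THF, 0 °C → rt
Reagents that add atoms: methyltriphenylphosphonium bromide, C[P+](c1ccccc1)(c1ccccc1)c1ccccc1.[Br-]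
Why: Wittig methylenation turns the formyl group into the vinyl group and leaves the trisubstituted (E)-alkene untouched, giving the diene C5=C10–C1=C2 with its substituent on the outside.

Step 4
Reactants: 3 (S)-3-acryloyl-4-benzyloxazolidin-2-one; 7 (E)-tert-butyldimethyl[(4-methylhexa-3,5-dien-1-yl)oxy]silane
Product: 8 (S)-4-benzyl-3-{(1R,2R)-2-[2-(tert-butyldimethylsilyloxy)ethyl]-3-methylcyclohex-3-ene-1-carbonyl}oxazolidin-2-one (cis adduct, acyl group on C4 and arm on C5 on the same face)
Conditions: Et2AlCl (1.4 equiv), CH2Cl2, −78 °C
Reagents that add atoms: none
Why: Auxiliary-controlled Lewis-acid Diels–Alder reaction: the aluminium-chelated s-cis acrylimide is attacked on the α-carbon face away from the benzyl group (Si face) in the endo mode, which sets C5 and places the arm cis to the acyl group. The terminal substituent of the diene directs its carbon (C5) onto the acrylate α-carbon, as is usual for 1-vinylcyclohexene-type dienes, although the C10 methyl opposes this.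

Step 5
Reactants: 8 the Diels–Alder imide
Product: 9 methyl (1R,2R)-2-[2-(tert-butyldimethylsilyloxy)ethyl]-3-methylcyclohex-3-ene-1-carboxylate
Conditions: MeOMgBr (from MeMgBr and MeOH), CH2Cl2–MeOH, 0 °C
Reagents that add atoms: methanol (as MeOMgBr), CO
Why: Magnesium methoxide methanolysis cleaves the exocyclic imide carbonyl and releases the auxiliary; any epimerisation at C4 does not matter because C4 is enolised in step 6.

Step 6
Reactants: 9 the cyclohexene methyl ester
Product: 11 methyl (1R,2S)-2-[2-(tert-butyldimethylsilyloxy)ethyl]-1,3-dimethylcyclohex-3-ene-1-carboxylate, via lithium enolate 10 (not isolated)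
Conditions: LiN(iPr)2, THF, −78 °C; MeI, DMPU, −78 → −20 °C
Reagents that add atoms: iodomethane, CI
Why: Ester enolate C-alkylation: the C5 arm is pseudo-axial (it avoids A(1,2) strain with the C10 methyl) and shields its face of the enolate, so the methyl group should enter anti to it. This creates quaternary C4 with the ester cis to the C5 arm.

Step 7
Reactants: 11 the methylated cyclohexene ester
Product: 12 methyl (2R,3R)-3-acetyl-5-(tert-butyldimethylsilyloxy)-2-methyl-2-(3-oxopropyl)pentanoate
Conditions: O3, CH2Cl2, −78 °C; PPh3, −78 °C → rt
Reagents that add atoms: ozone, [O-][O+]=O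
Why: Ozonolysis with reductive work-up cleaves the only C=C bond (C1=C10) and opens ring A to the C10 methyl ketone and the C1 aldehyde; the silyl ether and the ester are inert.

Step 8
Reactants: 12 the keto aldehyde
Product: 13 methyl (2R,3R)-3-acetyl-5-(tert-butyldimethylsilyloxy)-2-(3,3-dimethoxypropyl)-2-methylpentanoate
Conditions: MeOSiMe3 (2.5 equiv), Me3SiOTf (5 mol%), CH2Cl2, −78 °C; pyridine quench
Reagents that add atoms: methoxytrimethylsilane, CO[Si](C)(C)C
Why: Silyl-triflate-catalysed acetalisation at low temperature should take the aldehyde and leave the hindered α-branched methyl ketone; the aprotic medium spares the silyl ether.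

Step 9
Reactants: 13 the keto acetal; 14 trimethyl phosphonoacetate
Product: 15 dimethyl (2E,4S,5R)-4-[2-(tert-butyldimethylsilyloxy)ethyl]-5-(3,3-dimethoxypropyl)-3,5-dimethylhex-2-enedioate
Conditions: NaH, THF, 0 → 60 °C
Reagents that add atoms: none
Why: Horner–Wadsworth–Emmons olefination of the methyl ketone; the bulky α-branched residue on C10 should place the new ester trans to it and give the (E)-β-methyl enoate. The acetal keeps the C1 carbonyl out of the reaction.

Step 10
Reactants: 15 the enoate acetal
Product: 16 dimethyl (2E,4S,5R)-4-[2-(tert-butyldimethylsilyloxy)ethyl]-3,5-dimethyl-5-(3-oxopropyl)hex-2-enedioate (acyclic aldehyde enoate)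
Conditions: Et3SiOTf, 2,4,6-collidine, CH2Cl2, 0 °C; then H2O
Reagents that add atoms: water, O
Why: Chemoselective acetal cleavage through a collidinium intermediate that water hydrolyses to the aldehyde; these buffered conditions should leave the silyl ether and the enoate untouched.

Step 11
Reactants: 16 the acyclic aldehyde enoate
Product: 17 methyl (1R,2S,3S,4S)-2-[2-(tert-butyldimethylsilyloxy)ethyl]-4-hydroxy-3-(2-methoxy-2-oxoethyl)-1,3-dimethylcyclohexane-1-carboxylate (ring A hydroxy diester; labdane C4 R, C5 S, C10 S, C1 S)
Conditions: SmI2 (2.5 equiv, 0.1 M in THF), t-BuOH (3 equiv), THF, −78 → −20 °C, slow addition of 16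
Reagents that add atoms: none
Why: Divalent samarium transfers one electron to the aldehyde of 16 (the enoate is harder to reduce) and gives a samarium-bound C1 ketyl, a carbon nucleophile at a normally electrophilic carbon. The ketyl adds 6-exo-trig to C10, the β-carbon of the (E)-enoate, through a chair-like transition state; this forms C1–C10 and closes ring A, and a second electron transfer converts the α-ester radical into a samarium enolate that t-BuOH protonates at C9. The closest known reaction type is the SmI2-mediated 6-exo ketyl–olefin cyclisation of aldehydes onto α,β-unsaturated esters, which gives anti 2-(alkoxycarbonylmethyl)cyclohexanols. C10 is controlled by C5 and C4: in the reacting rotamer C5–H lies in the enoate plane (least allylic strain), the C6 arm is equatorial and the tether reaches C10 from the C4 side, so C20 becomes axial and C9 equatorial. The epimeric mode would put C9 axial, eclipsed with C4–C5 and syn-diaxial to the C4 ester, and the flipped chair would put the C6 arm axial. C1 is controlled by the ketyl oxygen with its bulky samarium, which takes the equatorial site anti to the enoate carbon, hence trans to C9 and cis to C20. The step needs the ketyl to add faster than it dimerises or is reduced further; the activated acceptor, the low ketyl concentration and the alcohol additive are meant to secure this. The C19 ester and the silyl ether are inert, and the anti product should be isolated as the open hydroxy diester.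

Step 12
Reactants: 17 the ring A hydroxy diester
Product: 18 methyl 4-[2-(tert-butyldimethylsilyloxy)ethyl]-3a,5-dimethyl-2-oxooctahydro-1-benzofuran-5-carboxylate (trans-fused γ-lactone between O1 and C8, configuration of 17)
Conditions: camphorsulfonic acid (cat.), toluene, 5 Å molecular sieves, 60 °C
Reagents that add atoms: none
Why: Acid-catalysed lactonisation: the equatorial C1 hydroxyl attacks the neighbouring acetate arm on quaternary C10 and closes the trans-fused five-membered lactone while the sieves take up the methanol. O1 cannot reach the C19 ester, and the aprotic medium spares the silyl ether.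

Step 13
Reactants: 19 (E)-3-methylpent-2-en-4-yn-1-ol
Product: 20 (E)-3-methylpenta-2,4-dien-1-ol
Conditions: H2 (1 atm), Pd/CaCO3 poisoned with Pb(OAc)2, quinoline, EtOAc, rt
Reagents that add atoms: none
Why: Semihydrogenation of the terminal alkyne on lead-poisoned palladium should stop at the vinyl group and keep the (E)-alkene.

Step 14
Reactants: 20 (E)-3-methylpenta-2,4-dien-1-ol
Product: 21 (E)-5-bromo-3-methylpenta-1,3-diene
Conditions: PBr3 (0.4 equiv), Et2O, −10 °C; used at once
Reagents that add atoms: phosphorus tribromide, BrP(Br)Br
Why: Conversion of the primary allylic alcohol into the bromide; the primary conjugated bromide is the favoured allylic isomer, so the (E)-geometry and the position of the halide should be kept.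

Step 15
Reactants: 18 the trans-fused lactone; 21 (E)-5-bromo-3-methylpenta-1,3-diene
Product: 23 methyl 4-[2-(tert-butyldimethylsilyloxy)ethyl]-3a,5-dimethyl-3-[(2E)-3-methylpenta-2,4-dien-1-yl]-2-oxooctahydro-1-benzofuran-5-carboxylate (side chain on C9 trans to the C20 methyl), via lactone lithium enolate 22 (not isolated)
Conditions: LiN(iPr)2 (1.1 equiv), THF, −78 °C; 21, DMPU, −78 → −40 °C
Reagents that add atoms: none
Why: Lactone enolate alkylation by SN2 attack on the primary dienylic bromide. The planar enolate lies in the mean plane of ring A and axial C20 on the adjacent C10 blocks its lower face, so the electrophile should enter from the face of H1 and H5. This sets C9 with the configuration of 30 (C11 becomes equatorial once ring B exists); the C19 ester has no α-hydrogen.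

Step 16
Reactants: 23 the alkylated lactone
Product: 25 S-ethyl thioester of the ring-opened acid with the C1 acetate (methyl ester at C19, silyl ether at C7, dienyl chain at C9), via aluminium alkoxide thioester 24 (not isolated)
Conditions: AlMe3 (2 equiv), EtSH (2.2 equiv), CH2Cl2, 0 °C → rt; then pyridine, DMAP, Ac2O (5 equiv), 0 °C → rt
Reagents that add atoms: ethanethiol, CCS; acetic anhydride, CC(=O)OC(C)=O
Why: Thiolysis of the strained lactone by the dialkylaluminium thiolate at the acyl carbon, then acetylation of the aluminium alkoxide in the same flask before it can close back onto the thioester. This installs the C1 acetate of 30 and an acyl donor at C8; the hindered axial C19 ester should not be thiolysed under these conditions, and the non-basic medium leaves C9 untouched.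

Step 17
Reactants: 25 the acetoxy thioester silyl ether
Product: 26 the corresponding C7 primary alcohol
Conditions: HF·pyridine, pyridine, THF, 0 °C → rt
Reagents that add atoms: none
Why: Buffered fluoride cleavage of the primary silyl ether; thioester, acetate, methyl ester and diene are stable to it.

Step 18
Reactants: 26 the C7 alcohol
Product: 27 the corresponding C7 primary iodide
Conditions: I2, PPh3, imidazole, CH2Cl2, 0 °C → rt
Reagents that add atoms: iodine, II
Why: Appel-type iodination of the unhindered primary alcohol under imidazole buffering, which is neutral enough for the diene, the acetate and the C9 centre.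

Step 19
Reactants: 27 the iodo thioester
Product: 29 methyl (1S,4R,5S,9S,10R)-1-acetoxy-8-oxo-17-norlabda-12E,14-dien-19-oate (ring B ketone; C9 configured as in 30), via alkylzinc iodide 28 (not isolated)
Conditions: Zn dust (activated with Me3SiCl and BrCH2CH2Br), N,N-dimethylacetamide, 40 °C; then PdCl2(PPh3)2 (10 mol%), toluene, rt, high dilution
Reagents that add atoms: none
Why: Fukuyama ketone synthesis run intramolecularly: zinc inserts into the primary C–I bond, zerovalent palladium adds to the C(acyl)–S bond, and transmetalation followed by reductive elimination closes the six-membered ring B at C7–C8. The alkylzinc does not add to the C19 ester or the acetate, and the neutral medium should leave C9 unepimerised.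

Step 20
Reactants: 29 the ring B ketone
Product: 30 methyl (1S,4R,5S,9R,10S,12E)-1-acetoxylabda-8(17),12,14-trien-19-oate (CNP0235031.1)
Conditions: Zn, CH2Br2, TiCl4 (reagent pre-formed in THF), CH2Cl2, 0 °C → rt
Reagents that add atoms: dibromomethane, BrCBr
Why: Takai–Lombardo methylenation: the gem-dimetallic methylene reagent is non-basic, so the C9 centre next to the carbonyl should not epimerise, and the acetate and the methyl ester are not methylenated.

## Compound list

1 | (S)-4-benzyloxazolidin-2-one | O=C1OC[C@H](Cc2ccccc2)N1 | starting material
2 | acryloyl chloride | C=CC(=O)Cl | starting material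
3 | (S)-3-acryloyl-4-benzyloxazolidin-2-one | C=CC(=O)N1[C@@H](Cc2ccccc2)COC1=O | intermediate
4 | 3-(tert-butyldimethylsilyloxy)propanal | O=CCCO[Si](C)(C)C(C)(C)C | starting material
5 | 2-(triphenylphosphoranylidene)propanal | CC(C=O)=P(c1ccccc1)(c1ccccc1)c1ccccc1 | starting material
6 | (E)-5-(tert-butyldimethylsilyloxy)-2-methylpent-2-enal | O=C/C(C)=C/CCO[Si](C)(C)C(C)(C)C | intermediate
7 | (E)-tert-butyldimethyl[(4-methylhexa-3,5-dien-1-yl)oxy]silane | C=C/C(C)=C/CCO[Si](C)(C)C(C)(C)C | intermediate
8 | (S)-4-benzyl-3-{(1R,2R)-2-[2-(tert-butyldimethylsilyloxy)ethyl]-3-methylcyclohex-3-ene-1-carbonyl}oxazolidin-2-one | CC(C)(C)[Si](C)(C)OCC[C@H]1C(C)=CCC[C@H]1C(=O)N2[C@@H](Cc3ccccc3)COC2=O | intermediate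
9 | methyl (1R,2R)-2-[2-(tert-butyldimethylsilyloxy)ethyl]-3-methylcyclohex-3-ene-1-carboxylate | CC(C)(C)[Si](C)(C)OCC[C@H]1C(C)=CCC[C@H]1C(=O)OC | intermediate
10 | lithium enolate of 9 | CC(C)(C)[Si](C)(C)OCC[C@H]1C(C)=CCCC1=C(OC)O[Li] | intermediate (not isolated)
11 | methyl (1R,2S)-2-[2-(tert-butyldimethylsilyloxy)ethyl]-1,3-dimethylcyclohex-3-ene-1-carboxylate | CC(C)(C)[Si](C)(C)OCC[C@H]1C(C)=CCC[C@@]1(C)C(=O)OC | intermediate
12 | methyl (2R,3R)-3-acetyl-5-(tert-butyldimethylsilyloxy)-2-methyl-2-(3-oxopropyl)pentanoate | O=CCC[C@@](C)(C(=O)OC)[C@@H](CCO[Si](C)(C)C(C)(C)C)C(C)=O | intermediate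
13 | methyl (2R,3R)-3-acetyl-5-(tert-butyldimethylsilyloxy)-2-(3,3-dimethoxypropyl)-2-methylpentanoate | COC(OC)CC[C@@](C)(C(=O)OC)[C@@H](CCO[Si](C)(C)C(C)(C)C)C(C)=O | intermediate
14 | trimethyl phosphonoacetate | COC(=O)CP(=O)(OC)OC | starting material
15 | dimethyl (2E,4S,5R)-4-[2-(tert-butyldimethylsilyloxy)ethyl]-5-(3,3-dimethoxypropyl)-3,5-dimethylhex-2-enedioate | COC(OC)CC[C@@](C)(C(=O)OC)[C@@H](CCO[Si](C)(C)C(C)(C)C)/C(C)=C/C(=O)OC | intermediate
16 | dimethyl (2E,4S,5R)-4-[2-(tert-butyldimethylsilyloxy)ethyl]-3,5-dimethyl-5-(3-oxopropyl)hex-2-enedioate (key-step precursor) | O=CCC[C@@](C)(C(=O)OC)[C@@H](CCO[Si](C)(C)C(C)(C)C)/C(C)=C/C(=O)OC | intermediate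
17 | methyl (1R,2S,3S,4S)-2-[2-(tert-butyldimethylsilyloxy)ethyl]-4-hydroxy-3-(2-methoxy-2-oxoethyl)-1,3-dimethylcyclohexane-1-carboxylate (key-step product) | COC(=O)C[C@]1(C)[C@@H](O)CC[C@@](C)(C(=O)OC)[C@H]1CCO[Si](C)(C)C(C)(C)C | intermediate
18 | trans-fused O1–C8 γ-lactone of 17 | O=C1C[C@]2(C)[C@@H](O1)CC[C@@](C)(C(=O)OC)[C@H]2CCO[Si](C)(C)C(C)(C)C | intermediate
19 | (E)-3-methylpent-2-en-4-yn-1-ol | C#C/C(C)=C/CO | starting material
20 | (E)-3-methylpenta-2,4-dien-1-ol | C=C/C(C)=C/CO | intermediate
21 | (E)-5-bromo-3-methylpenta-1,3-diene | C=C/C(C)=C/CBr | intermediate
22 | lithium enolate of lactone 18 | [Li]OC1=C[C@]2(C)[C@@H](O1)CC[C@@](C)(C(=O)OC)[C@H]2CCO[Si](C)(C)C(C)(C)C | intermediate (not isolated)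
23 | lactone 18 carrying the (2E)-3-methylpenta-2,4-dienyl chain on C9, trans to C20 | O=C1[C@@H](C/C=C(C)/C=C)[C@]2(C)[C@@H](O1)CC[C@@](C)(C(=O)OC)[C@H]2CCO[Si](C)(C)C(C)(C)C | intermediate
24 | dimethylaluminium C1 alkoxide of the ring-opened S-ethyl thioester | CCSC(=O)[C@@H](C/C=C(C)/C=C)[C@]1(C)[C@@H](O[Al](C)C)CC[C@@](C)(C(=O)OC)[C@H]1CCO[Si](C)(C)C(C)(C)C | intermediate (not isolated)
25 | C1 acetate, C8 S-ethyl thioester, C7 silyl ether | CCSC(=O)[C@@H](C/C=C(C)/C=C)[C@]1(C)[C@@H](OC(C)=O)CC[C@@](C)(C(=O)OC)[C@H]1CCO[Si](C)(C)C(C)(C)C | intermediate
26 | C1 acetate, C8 S-ethyl thioester, C7 alcohol | CCSC(=O)[C@@H](C/C=C(C)/C=C)[C@]1(C)[C@@H](OC(C)=O)CC[C@@](C)(C(=O)OC)[C@H]1CCO | intermediate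
27 | C1 acetate, C8 S-ethyl thioester, C7 iodide | CCSC(=O)[C@@H](C/C=C(C)/C=C)[C@]1(C)[C@@H](OC(C)=O)CC[C@@](C)(C(=O)OC)[C@H]1CCI | intermediate
28 | C7 alkylzinc iodide of 27 | CCSC(=O)[C@@H](C/C=C(C)/C=C)[C@]1(C)[C@@H](OC(C)=O)CC[C@@](C)(C(=O)OC)[C@H]1CC[Zn]I | intermediate (not isolated)
29 | methyl (1S,4R,5S,9S,10R)-1-acetoxy-8-oxo-17-norlabda-12E,14-dien-19-oate | C=C/C(C)=C/C[C@@H]1C(=O)CC[C@H]2[C@@]1(C)[C@@H](OC(C)=O)CC[C@@]2(C)C(=O)OC | intermediate
30 | methyl (1S,4R,5S,9R,10S,12E)-1-acetoxylabda-8(17),12,14-trien-19-oate (CNP0235031.1) | C=C/C(C)=C/C[C@@H]1C(=C)CC[C@H]2[C@@]1(C)[C@@H](OC(C)=O)CC[C@@]2(C)C(=O)OC | target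

## Step count and least certain steps

Total step count: 20. Longest linear sequence: 17 steps (steps 2–12 and 15–20, from aldehyde 4); steps 1, 13 and 14 prepare the imide and the side-chain bromide.

**Step 11 (key step).** Two processes are most likely to go wrong. The ketyl may be reduced to the primary alcohol or couple to a pinacol faster than it adds to the congested β,β-disubstituted C10. Facial discrimination at C10 may also be incomplete, because the chair must place either C20 or C9 syn-axial to the C4 ester. Fallback: from 16 the ketyl would be generated as an O-stannyl ketyl in a radical chain (Bu3SnH, azobisisobutyronitrile, benzene, 80 °C, slow addition). The tin-bound ketyl adds reversibly to C10, which favours the anti chair product; the α-ester radical is quenched by hydrogen-atom transfer instead of a second reduction, and destannylation on work-up returns the route at 17. No new isolated compound arises.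

**Step 9.** Addition of the phosphonate anion to the hindered α-branched methyl ketone may be slow enough for three competing processes: enolisation toward C20, Claisen-type closure of that enolate onto the C19 ester, and epimerisation at C5. Fallback: from 13 a Peterson olefination would be used. The lithium enolate of methyl (trimethylsilyl)acetate is added at −78 °C and eliminates on warming, which should give 15 together with its (Z)-isomer F2. F2 is either separated or carried along with 15, because C9 becomes a methylene in step 11 and both geometries are expected to converge on 17; the route is rejoined at 15.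

**Step 19.** Oxidative addition of zerovalent palladium into the hindered α-branched thioester may be slower than protonolysis of the alkylzinc, which would lead to simple reduction at C7 instead of ring closure. Fallback: ring B would be closed without a C8 carbonyl, setting out from 23. Reduction with iBu2AlH at −78 °C gives the lactol F5. Homologation with dimethyl (1-diazo-2-oxopropyl)phosphonate and K2CO3 in methanol gives the alkynol F6 (C8≡C17), whose hydroxyl is acetylated to F7. Desilylation with HF·pyridine gives the alcohol F8 and iodination (I2, PPh3, imidazole) the iodide F9. Treatment of F9 with (Me3Si)3SiH and azobisisobutyronitrile in benzene at 80 °C should close ring B by 6-exo-dig attack of the C7 radical on C8, and hydrogen transfer to the vinyl radical gives the exocyclic methylene directly. The route is rejoined at 30.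

**Step 15.** The dienylic bromide 21 may ionise, react by SN2′ attack or polymerise faster than it alkylates the hindered lactone enolate, and facial discrimination could be eroded at higher temperature. Fallback: the chain would be introduced as an enyne and the diene unveiled afterwards, setting out from 19 and 18. Bromination of 19 with PBr3 gives the enynyl bromide F3, alkylation of enolate 22 with F3 gives the enyne lactone F4, and semihydrogenation of F4 (H2, Pd/CaCO3 poisoned with Pb(OAc)2, quinoline) returns the route at 23.

**Step 4.** The C10 methyl of the diene opposes the directing effect of the terminal substituent, so regiochemical leakage is possible. The trisubstituted diene may also oligomerise under the aluminium Lewis acid, and loss of endo control would erode the enantiomeric purity at C5. Fallback: stereocontrol would be moved from the auxiliary to a catalyst, setting out from 7. The diene would react with 2,2,2-trifluoroethyl acrylate under the Tf2NH-activated oxazaborolidine made from α,α-diphenylprolinol and o-tolylboronic acid, in the enantiomeric form whose facial model opens the α-Si face of the acrylate, to give the trifluoroethyl ester F1. Transesterification of F1 with NaOMe in methanol returns the route at 9.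

## Further compounds

F0 | step 11 | none | none
F1 | step 4 | 2,2,2-trifluoroethyl (1R,2R)-2-[2-(tert-butyldimethylsilyloxy)ethyl]-3-methylcyclohex-3-ene-1-carboxylate | CC(C)(C)[Si](C)(C)OCC[C@H]1C(C)=CCC[C@H]1C(=O)OCC(F)(F)F
F2 | step 9 | (2Z)-isomer of 15 | COC(OC)CC[C@@](C)(C(=O)OC)[C@@H](CCO[Si](C)(C)C(C)(C)C)/C(C)=C\C(=O)OC
F3 | step 15 | (E)-5-bromo-3-methylpent-3-en-1-yne | C#C/C(C)=C/CBr
F4 | step 15 | lactone 18 carrying the (2E)-3-methylpent-2-en-4-ynyl chain on C9 | O=C1[C@@H](C/C=C(C)/C#C)[C@]2(C)[C@@H](O1)CC[C@@](C)(C(=O)OC)[C@H]2CCO[Si](C)(C)C(C)(C)C
F5 | step 19 | lactol from 23 (C8 hemiacetal) | OC1[C@@H](C/C=C(C)/C=C)[C@]2(C)[C@@H](O1)CC[C@@](C)(C(=O)OC)[C@H]2CCO[Si](C)(C)C(C)(C)C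
F6 | step 19 | C8≡C17 alkyne with free C1 hydroxyl | C#C[C@@H](C/C=C(C)/C=C)[C@]1(C)[C@@H](O)CC[C@@](C)(C(=O)OC)[C@H]1CCO[Si](C)(C)C(C)(C)C
F7 | step 19 | C1 acetate of F6 | C#C[C@@H](C/C=C(C)/C=C)[C@]1(C)[C@@H](OC(C)=O)CC[C@@](C)(C(=O)OC)[C@H]1CCO[Si](C)(C)C(C)(C)C
F8 | step 19 | C7 alcohol from F7 | C#C[C@@H](C/C=C(C)/C=C)[C@]1(C)[C@@H](OC(C)=O)CC[C@@](C)(C(=O)OC)[C@H]1CCO
F9 | step 19 | C7 iodide from F8 | C#C[C@@H](C/C=C(C)/C=C)[C@]1(C)[C@@H](OC(C)=O)CC[C@@](C)(C(=O)OC)[C@H]1CCI
A1 | alternative 1 | (bromomethyl)dimethylsilyl ether of the Δ5(10)-octalin-1-ol with C4 ester and C8 ketal | COC(=O)[C@]1(C)CC[C@H](O[Si](C)(C)CBr)C2=C1CCC1(OCCO1)C2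
A2 | alternative 1 | trans-decalin oxasilolane with C8 ketal | COC(=O)[C@]1(C)CC[C@@H]2O[Si](C)(C)C[C@@]23CC4(OCCO4)CC[C@H]13
A3 | alternative 2 | C1 4-(tert-butyldimethylsilyloxy)but-2-ynoate of the ring A dienol | COC(=O)[C@]1(C)CC[C@@H](OC(=O)C#CCO[Si](C)(C)C(C)(C)C)C(C)=C1C=C
A4 | alternative 2 | tricyclic alkylidene lactone | COC(=O)[C@]1(C)CC[C@H]2OC(=O)C3=C(CO[Si](C)(C)C(C)(C)C)CC=C1[C@@]23C
A5 | alternative 3 | acyclic (Z)-2-silyloxy diene tethered to a (Z)-2-methyl enoate | C=C/C(O[Si](C)(C)C(C)(C)C)=C(\C)[C@H](CCO[Si](c1ccccc1)(c1ccccc1)C(C)(C)C)C(=C)CC/C=C(/C)C(=O)OC
A6 | alternative 3 | trans-octalin silyl enol ether | CC(C)(C)[Si](c1ccccc1)(c1ccccc1)OCC[C@@H]1C(=C)CC[C@H]2[C@@]1(C)C(O[Si](C)(C)C(C)(C)C)=CC[C@@]2(C)C(=O)OC
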